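**Plan**
- Retrosynthetic cuts, in order: the three O–Si bonds that mask the quinone and the C5 phenol; the ester C–O bond; the prenyl C=C bond (cross-metathesis); the ArCH(OH)–CH2 bond (allylation); the C7–CHO bond (formylation of a bromide); and, in the quinone ring, the C2–C3 and C1–C8a bonds.
- The last cut leaves an aroyl sulfoxonium ylide on ring B (acyl carbon = C4, ylide carbon = C3) and vinylene carbonate (C1–C2, with the C1 oxygen already in place). One rhodium-catalysed C–H annulation should join them and deliver the new ring at the hydroquinone oxidation level.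
- Enabling feature: ring B has a single free C–H (C8a), lying between the acyl group on C4a and the C8 methoxy group, because C5 carries the protected oxygen. The C5 and C8 oxygens are told apart beforehand by chelation-controlled demethylation next to the ester.
- Forward order: benzoate (ring B) → ylide → quinone ring → reductive silylation → C7 bromide to aldehyde → allyl → prenyl → ester → desilylation and air oxidation.
- Stereochemistry: the only stereocenter (R) comes from a reagent-controlled Brown allylboration with (+)-Ipc2B(allyl); no later step breaks a bond at this carbon.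

Key step: step 5

Remark: all naphthalene compounds are numbered as the target quinone (C1 and C4 are the quinone or hydroquinone carbons, C5 carries the free or protected hydroxyl, C7 the bromine or side chain, C8 the methoxy group), also where the lowest-locant rule would number the ring the other way round.

**Route**

Step 1
Reactants: 1 4-bromo-2,5-dimethoxybenzaldehyde
Product: 2 methyl 4-bromo-2,5-dimethoxybenzoate
Conditions: I2, KOH, MeOH, 0 °C
Reagents that add atoms: methanol, SMILES CO
Why: Oxidative esterification of an aldehyde: the methyl hemiacetal should be oxidized by hypoiodite to the methyl ester, which provides the acyl carbon that becomes C4.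

Step 2
Reactants: 2 methyl 4-bromo-2,5-dimethoxybenzoate
Product: 3 methyl 4-bromo-2-hydroxy-5-methoxybenzoate
Conditions: BCl3 (1.2 equiv), CH2Cl2, −78 → 0 °C; aqueous work-up
Reagents that add atoms: none
Why: Chelation-controlled aryl methyl ether cleavage: BCl3 held by the ester carbonyl should cleave only the ortho methoxy group, which tells the future C5 oxygen apart from the C8 methoxy group.

Step 3
Reactants: 3 methyl 4-bromo-2-hydroxy-5-methoxybenzoate
Product: 4 methyl 4-bromo-5-methoxy-2-[(4-methoxyphenyl)methoxy]benzoate
Conditions: 4-methoxybenzyl chloride, K2CO3, DMF, 60 °C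
Reagents that add atoms: 4-methoxybenzyl chloride, SMILES COc1ccc(CCl)cc1
Why: Williamson ether synthesis on the phenoxide installs a base-stable PMB ether that blocks C5 and keeps the phenol from attacking the ylide carbon later.

Step 4
Reactants: 4 methyl 4-bromo-5-methoxy-2-[(4-methoxyphenyl)methoxy]benzoate
Product: 5 1-{4-bromo-5-methoxy-2-[(4-methoxyphenyl)methoxy]phenyl}-2-[dimethyl(oxo)-λ6-sulfanylidene]ethan-1-one
Conditions: trimethylsulfoxonium iodide (3 equiv), KOtBu (3 equiv), THF, reflux; then 4, 0 °C → rt
Reagents that add atoms: trimethylsulfoxonium iodide, SMILES C[S+](C)(C)=O.[I-]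
Why: Acylation of dimethylsulfoxonium methylide by the methyl ester (ylide acylation with the Corey–Chaykovsky reagent) should give the stabilized β-keto sulfoxonium ylide, the aryl bromide and the PMB ether being inert to the ylide.

Step 5
Reactants: 5 the aroyl sulfoxonium ylide; 6 vinylene carbonate
Product: 10 7-bromo-5-hydroxy-8-methoxynaphthalene-1,4-dione, via hydroxy enone 7 (not isolated), via hydroquinone 8 (not isolated), via PMB quinone 9 (not isolated)
Conditions: 6 (2 equiv), [Cp*RhCl2]2 (4 mol %), AgSbF6 (16 mol %), NaOAc (30 mol %), ClCH2CH2Cl, 80 °C, Ar; then DDQ (3 equiv), CH2Cl2/H2O, rt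
Reagents that add atoms: none
Why: Proposed new method: acetate-assisted rhodation of the only free ortho C–H of 5 (C8a, between the acyl and methoxy groups) gives a five-membered rhodacycle bound through the ylide carbon, syn insertion of the C=C bond of 6 into the aryl–rhodium bond forms C8a–C1, loss of DMSO turns the ylide carbon into a rhodium carbene, and 1,1-migratory insertion of the C2 alkyl group forms C2–C3. The rhodium enolate so formed should expel the carbonate oxygen on C2 in an E1cB-like β-oxygen elimination, CO2 is lost to give hydroxy enone 7, and tautomerization gives hydroquinone 8 without any external oxidant; DDQ then oxidizes 8 to quinone 9 and cleaves its PMB ether to give 10, both known reactions. The closest known reaction type is the Cp*Rh-catalyzed (4+2) annulation of aroyl sulfoxonium ylides with internal alkynes to 1-naphthols, and vinylene carbonate is an established two-carbon partner in Cp*Rh C–H annulations of benzamides; only their combination is new. The six-membered ring is closed by carbene migratory insertion inside a seven-membered rhodacycle, overall an intermolecular formal (4+2) annulation, and no stereocenter remains in the product. Site selectivity is secured by the OPMB group, which blocks the other ortho position, and the oxygen is kept on C1 because only the C2 oxygen is β to the enolate. The step also needs carbene insertion to outrun β-oxygen elimination from the first alkyl–rhodium species, which the cis-fused carbonate ring should favor by holding the C1–O bond out of line with the C2–Rh bond.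

Step 6
Reactants: 10 7-bromo-5-hydroxy-8-methoxynaphthalene-1,4-dione
Product: 12 7-bromo-1,4,5-tris(tert-butyldimethylsilyloxy)-8-methoxynaphthalene, via naphthalenetriol 11 (not isolated)
Conditions: Na2S2O4, EtOAc/H2O, rt, Ar; then TBSOTf (4 equiv), 2,6-lutidine, CH2Cl2, 0 °C → rt
Reagents that add atoms: tert-butyldimethylsilyl trifluoromethanesulfonate, SMILES CC(C)(C)[Si](C)(C)OS(=O)(=O)C(F)(F)F
Why: Dithionite should reduce the quinone to the hydroquinone and the silyl triflate then silylates all three phenols (reductive protection), which hides the quinone from the organolithium and allylborane reagents that follow.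

Step 7
Reactants: 12 7-bromo-1,4,5-tris(tert-butyldimethylsilyloxy)-8-methoxynaphthalene
Product: 14 1,4,5-tris(tert-butyldimethylsilyloxy)-8-methoxynaphthalene-7-carbaldehyde, via aryllithium 13 (not isolated)
Conditions: n-BuLi (1.1 equiv), THF, −78 °C; DMF, −78 → 0 °C; aq NH4Cl
Reagents that add atoms: N,N-dimethylformamide, SMILES CN(C)C=O
Why: Bromine–lithium exchange followed by formylation with DMF (Bouveault aldehyde synthesis) should work because exchange at −78 °C is faster than attack on the aryl silyl ethers and no silyloxy group is ortho to the lithiated carbon.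

Step 8
Reactants: 14 1,4,5-tris(tert-butyldimethylsilyloxy)-8-methoxynaphthalene-7-carbaldehyde
Product: 15 (1R)-1-[1,4,5-tris(tert-butyldimethylsilyloxy)-8-methoxynaphthalen-7-yl]but-3-en-1-ol
Conditions: (+)-Ipc2B(allyl) (1.3 equiv, the reagent of the (−)-α-pinene series), Et2O, −78 °C; then 2-aminoethanol, rt
Reagents that add atoms: (+)-B-allyldiisopinocampheylborane, SMILES C=CCB([C@H]1C[C@H]2C[C@@H]([C@@H]1C)C2(C)C)[C@H]1C[C@H]2C[C@@H]([C@@H]1C)C2(C)C
Why: Brown allylboration: the allyl group is transferred through a closed chair transition state in which the isopinocampheyl groups of the (+)-reagent expose the Re face of the aldehyde, which should set the (R) carbinol center by reagent control.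

Step 9
Reactants: 15 (1R)-1-[1,4,5-tris(tert-butyldimethylsilyloxy)-8-methoxynaphthalen-7-yl]but-3-en-1-ol
Product: 16 (1R)-1-[1,4,5-tris(tert-butyldimethylsilyloxy)-8-methoxynaphthalen-7-yl]-4-methylpent-3-en-1-ol
Conditions: 2-methylbut-2-ene (large excess), second-generation Grubbs catalyst RuCl2(=CHPh)(H2IMes)(PCy3) (5 mol %), CH2Cl2, 40 °C, sealed tube
Reagents that add atoms: 2-methylbut-2-ene, SMILES CC=C(C)C
Why: Olefin cross-metathesis with a large excess of 2-methylbut-2-ene should exchange the terminal methylene for an isopropylidene group and so give the prenyl-type trisubstituted alkene without touching the carbinol center.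

Step 10
Reactants: 16 the (R)-prenyl carbinol; 17 3-methylbut-2-enoic acid
Product: 18 (1R)-1-[1,4,5-tris(tert-butyldimethylsilyloxy)-8-methoxynaphthalen-7-yl]-4-methylpent-3-enyl 3-methylbut-2-enoate
Conditions: 17 (1.5 equiv), DCC, DMAP (0.2 equiv), CH2Cl2, 0 °C → rt
Reagents that add atoms: none
Why: Steglich esterification (carbodiimide activation, DMAP acyl transfer) acylates the only free hydroxyl at oxygen, so the C–O bond of the stereocenter is not broken and the (R) configuration should be kept.

Step 11
Reactants: 18 the tris-silyl ester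
Product: 20 (1R)-1-(5-hydroxy-8-methoxy-1,4-dioxo-1,4-dihydronaphthalen-7-yl)-4-methylpent-3-enyl 3-methylbut-2-enoate, via hydroquinone ester 19 (not isolated)
Conditions: TBAF (3.5 equiv), AcOH (4 equiv), THF, 0 °C → rt; then stirred under air (O2)
Reagents that add atoms: none
Why: Fluoride should cleave the three aryl silyl ethers under acetic acid buffering and the freed 1,4-hydroquinone is oxidized by air to the quinone (desilylation then autoxidation), while the C5 oxygen can only end as the hydrogen-bonded phenol because C8 carries a methyl ether.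

**Compound list**

1 | 4-bromo-2,5-dimethoxybenzaldehyde | COc1cc(C=O)c(OC)cc1Br | starting material
2 | methyl 4-bromo-2,5-dimethoxybenzoate | COC(=O)c1cc(OC)c(Br)cc1OC | intermediate
3 | methyl 4-bromo-2-hydroxy-5-methoxybenzoate | COC(=O)c1cc(OC)c(Br)cc1O | intermediate
4 | methyl 4-bromo-5-methoxy-2-[(4-methoxyphenyl)methoxy]benzoate | COC(=O)c1cc(OC)c(Br)cc1OCc1ccc(OC)cc1 | intermediate
5 | 1-{4-bromo-5-methoxy-2-[(4-methoxyphenyl)methoxy]phenyl}-2-[dimethyl(oxo)-λ6-sulfanylidene]ethan-1-one | CS(C)(=O)=CC(=O)c1cc(OC)c(Br)cc1OCc1ccc(OC)cc1 | intermediate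
6 | vinylene carbonate (1,3-dioxol-2-one) | O=C1OC=CO1 | starting material
7 | 7-bromo-1-hydroxy-8-methoxy-5-[(4-methoxyphenyl)methoxy]naphthalen-4(1H)-one (racemic) | COc1c(Br)cc(OCc2ccc(OC)cc2)c2C(=O)C=CC(O)c12 | intermediate (not isolated)
8 | 7-bromo-8-methoxy-5-[(4-methoxyphenyl)methoxy]naphthalene-1,4-diol | COc1c(Br)cc(OCc2ccc(OC)cc2)c2c(O)ccc(O)c12 | intermediate (not isolated)
9 | 7-bromo-8-methoxy-5-[(4-methoxyphenyl)methoxy]naphthalene-1,4-dione | COc1c(Br)cc(OCc2ccc(OC)cc2)c2c1C(=O)C=CC2=O | intermediate (not isolated)
10 | 7-bromo-5-hydroxy-8-methoxynaphthalene-1,4-dione | COc1c(Br)cc(O)c2c1C(=O)C=CC2=O | intermediate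
11 | 7-bromo-8-methoxynaphthalene-1,4,5-triol | COc1c(Br)cc(O)c2c(O)ccc(O)c12 | intermediate (not isolated)
12 | 7-bromo-1,4,5-tris(tert-butyldimethylsilyloxy)-8-methoxynaphthalene | COc1c(Br)cc(O[Si](C)(C)C(C)(C)C)c2c(O[Si](C)(C)C(C)(C)C)ccc(O[Si](C)(C)C(C)(C)C)c12 | intermediate
13 | [1,4,5-tris(tert-butyldimethylsilyloxy)-8-methoxynaphthalen-7-yl]lithium | COc1c([Li])cc(O[Si](C)(C)C(C)(C)C)c2c(O[Si](C)(C)C(C)(C)C)ccc(O[Si](C)(C)C(C)(C)C)c12 | intermediate (not isolated)
14 | 1,4,5-tris(tert-butyldimethylsilyloxy)-8-methoxynaphthalene-7-carbaldehyde | COc1c(C=O)cc(O[Si](C)(C)C(C)(C)C)c2c(O[Si](C)(C)C(C)(C)C)ccc(O[Si](C)(C)C(C)(C)C)c12 | intermediate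
15 | (1R)-1-[1,4,5-tris(tert-butyldimethylsilyloxy)-8-methoxynaphthalen-7-yl]but-3-en-1-ol | COc1c([C@H](O)CC=C)cc(O[Si](C)(C)C(C)(C)C)c2c(O[Si](C)(C)C(C)(C)C)ccc(O[Si](C)(C)C(C)(C)C)c12 | intermediate
16 | (1R)-1-[1,4,5-tris(tert-butyldimethylsilyloxy)-8-methoxynaphthalen-7-yl]-4-methylpent-3-en-1-ol | COc1c([C@H](O)CC=C(C)C)cc(O[Si](C)(C)C(C)(C)C)c2c(O[Si](C)(C)C(C)(C)C)ccc(O[Si](C)(C)C(C)(C)C)c12 | intermediate
17 | 3-methylbut-2-enoic acid | CC(C)=CC(=O)O | starting material
18 | (1R)-1-[1,4,5-tris(tert-butyldimethylsilyloxy)-8-methoxynaphthalen-7-yl]-4-methylpent-3-enyl 3-methylbut-2-enoate | COc1c([C@@H](CC=C(C)C)OC(=O)C=C(C)C)cc(O[Si](C)(C)C(C)(C)C)c2c(O[Si](C)(C)C(C)(C)C)ccc(O[Si](C)(C)C(C)(C)C)c12 | intermediate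
19 | (1R)-1-(1,4,5-trihydroxy-8-methoxynaphthalen-7-yl)-4-methylpent-3-enyl 3-methylbut-2-enoate | COc1c([C@@H](CC=C(C)C)OC(=O)C=C(C)C)cc(O)c2c(O)ccc(O)c12 | intermediate (not isolated)
20 | (1R)-1-(5-hydroxy-8-methoxy-1,4-dioxo-1,4-dihydronaphthalen-7-yl)-4-methylpent-3-enyl 3-methylbut-2-enoate | COc1c([C@@H](CC=C(C)C)OC(=O)C=C(C)C)cc(O)c2c1C(=O)C=CC2=O | target

**Step count and risks**

Total steps: 11. Longest linear sequence: 11 steps (1 → 20).

Steps most likely to fail:

1. Step 5 (the step proposed as new). C–H rhodation at a position flanked by two substituents may be slow, and β-oxygen elimination may take place before the carbene insertion and so lead the catalytic cycle away from ring closure. Fallback with known chemistry, from 5 back to 8: the same two ring bonds are made by a xanthate group-transfer radical addition and a radical cyclization onto the arene. HCl in dioxane should convert 5 into the α-chloro ketone F1. KSC(S)OEt in acetone gives the S-phenacyl xanthate F2. Radical addition to vinyl acetate, started by dilauroyl peroxide in refluxing ethyl acetate, forms C2–C3 and gives the xanthate adduct F3. A stoichiometric amount of the peroxide in refluxing 1,2-dichloroethane closes C1–C8a and gives the acetoxy tetralone F4. K2CO3 in MeOH frees the hydroxy tetralone F5, and Dess–Martin periodinane gives the 1,4-diketone F6. With Et3N this enolizes to hydroquinone 8, and the DDQ treatment of step 5 then leads on to 10.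

2. Step 10. Acylation of the hindered carbinol next to the C8 methoxy group may be slow, the electron-rich benzylic position may ionize with loss of configuration, and the double bond of the activated acid may migrate through a vinylketene. Fallback from 16 back to 18: DCC/DMAP coupling with (diethoxyphosphoryl)acetic acid, an unhindered acid that cannot deconjugate, gives the phosphonoacetate F7. A Horner–Wadsworth–Emmons reaction with acetone (NaH, THF, 0 °C → rt) then builds the 3-methylbut-2-enoate double bond in place.

3. Step 11. The benzylic acyloxy group may be lost at the electron-rich hydroquinone stage before oxidation (ionization through an extended quinone methide), or the ester may be cleaved by fluoride. Fallback from 16 to 20, with the order of the last two operations reversed: TBAF/AcOH in THF followed by air gives the tetraol F8, which autoxidizes to the hydroxy quinone F9. The secondary alcohol of F9 is then esterified with 17 (DCC, catalytic DMAP, CH2Cl2, 0 °C); the C5 phenol, hydrogen-bonded to the C4 carbonyl, should not react.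

**Further compounds**

F1 | step 5 | 1-{4-bromo-5-methoxy-2-[(4-methoxyphenyl)methoxy]phenyl}-2-chloroethan-1-one | O=C(CCl)c1cc(OC)c(Br)cc1OCc1ccc(OC)cc1
F2 | step 5 | S-(2-{4-bromo-5-methoxy-2-[(4-methoxyphenyl)methoxy]phenyl}-2-oxoethyl) O-ethyl carbonodithioate | CCOC(=S)SCC(=O)c1cc(OC)c(Br)cc1OCc1ccc(OC)cc1
F3 | step 5 | 4-{4-bromo-5-methoxy-2-[(4-methoxyphenyl)methoxy]phenyl}-1-[(ethoxycarbonothioyl)sulfanyl]-4-oxobutyl acetate (racemic) | CCOC(=S)SC(CCC(=O)c1cc(OC)c(Br)cc1OCc1ccc(OC)cc1)OC(C)=O
F4 | step 5 | 7-bromo-8-methoxy-5-[(4-methoxyphenyl)methoxy]-4-oxo-1,2,3,4-tetrahydronaphthalen-1-yl acetate (racemic) | COc1c(Br)cc(OCc2ccc(OC)cc2)c2C(=O)CCC(OC(C)=O)c12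
F5 | step 5 | 7-bromo-1-hydroxy-8-methoxy-5-[(4-methoxyphenyl)methoxy]-2,3-dihydronaphthalen-4(1H)-one (racemic) | COc1c(Br)cc(OCc2ccc(OC)cc2)c2C(=O)CCC(O)c12
F6 | step 5 | 7-bromo-8-methoxy-5-[(4-methoxyphenyl)methoxy]-2,3-dihydronaphthalene-1,4-dione | COc1c(Br)cc(OCc2ccc(OC)cc2)c2C(=O)CCC(=O)c12
F7 | step 10 | (1R)-1-[1,4,5-tris(tert-butyldimethylsilyloxy)-8-methoxynaphthalen-7-yl]-4-methylpent-3-enyl (diethoxyphosphoryl)acetate | COc1c([C@@H](CC=C(C)C)OC(=O)CP(=O)(OCC)OCC)cc(O[Si](C)(C)C(C)(C)C)c2c(O[Si](C)(C)C(C)(C)C)ccc(O[Si](C)(C)C(C)(C)C)c12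
F8 | step 11 | 7-[(1R)-1-hydroxy-4-methylpent-3-enyl]-8-methoxynaphthalene-1,4,5-triol | COc1c([C@H](O)CC=C(C)C)cc(O)c2c(O)ccc(O)c12
F9 | step 11 | 5-hydroxy-7-[(1R)-1-hydroxy-4-methylpent-3-enyl]-8-methoxynaphthalene-1,4-dione | COc1c([C@H](O)CC=C(C)C)cc(O)c2c1C(=O)C=CC2=O
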